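Numbering: C1 ring ketone, C2–C3 ring CH2CH2, C4(CH3)/C5 epoxide, C6 lactone CH–O, C7 ring carbon of the butenolide C=C, C8 CH–O-propionyl, C9 CH2, C10 C(CH3)OAc. C11, C12 (C=O) and C13 (CH2OAc) lie outside the carbocycle.
Cuts: the epoxide O (last step); the butenolide back to a C7=C11(CH2O)2 acetonide; then C2–C3 of the ten-membered carbocycle; then the tether ester C–O, C7–C8 and C5–C6.
Enabling feature: C1(=O)–C2–C3–C4(CH3)=C5 is an α-allylated ketone, and C10 bears no H, so C1 can enolise only towards C2. Putting CO2 back between C2 and C3 gives a 12-membered allyl β-keto lactone, and Pd(0) expels CO2 and contracts it 12 → 10.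
Forward: the chain is joined from three pieces (C8–C10/C1 from citramalic acid; C11–C13, C7 and C6 from dihydroxyacetone acetonide, CBr4 and DMF; C3–C5 from a propargyl ether). Rings then arise in the order 12-membered lactone (acylketene capture) → ten-membered carbocycle → butenolide → epoxide.
Stereochemistry: C10 is bought ((R)-citramalic acid), C6 comes from Zn–ProPhenol alkynylation and C8 from CBS reduction. E-C4=C5 comes from directed hydroalumination/Negishi coupling and is kept through the syn-allyl complex. The C4/C5 epoxide is relayed from C6 by peripheral attack on the ten-membered ring.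

Key step: step 17

Assumption: the catalyst enantiomers named in steps 6 and 11 follow the usual facial models (Re-face alkynyl transfer for (R,R)-ProPhenol; alkenyl = large group for CBS). Both antipodes of each are sold, so the sense can be matched to the drawn product.

Step 1
Reactants: 1 (R)-citramalic acid
Product: 2 diallyl (R)-citramalate
Conditions: allyl bromide, K2CO3, DMF, rt
Reagents that add atoms: allyl bromide C=CCBr
Why: Carboxylate O-alkylation (SN2) esterifies both acids without touching the tertiary carbinol, so the bought stereocentre (future C10, R) is carried on unchanged.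

Step 2
Reactants: 2 diallyl (R)-citramalate
Product: 3 diallyl (R)-2-(tert-butyldimethylsilyloxy)-2-methylbutanedioate
Conditions: TBSOTf, 2,6-lutidine, CH2Cl2, 0 °C to rt
Reagents that add atoms: TBSOTf CC(C)(C)[Si](C)(C)OS(=O)(=O)C(F)(F)F
Why: Silyl triflate silylation is the standard protection of a hindered tertiary alcohol and gives an ether that should survive the later organolithium, borane and Pd(0) steps.

Step 3
Reactants: 3 diallyl (R)-2-(tert-butyldimethylsilyloxy)-2-methylbutanedioate
Product: 4 allyl (R)-2-(tert-butyldimethylsilyloxy)-4-[methoxy(methyl)amino]-2-methyl-4-oxobutanoate (East piece, C8–C10 and C1)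
Conditions: MeNH(OMe)·HCl, i-PrMgCl, THF, −20 °C
Reagents that add atoms: N,O-dimethylhydroxylamine hydrochloride CNOC.Cl
Why: Magnesium amide aminolysis (Weinreb amide formation from an ester) should attack only the unhindered CH2–CO2allyl group, because the other ester is shielded by the fully substituted silyloxy carbon.

Step 4
Reactants: 5 2,2-dimethyl-1,3-dioxan-5-one
Product: 6 5-(dibromomethylene)-2,2-dimethyl-1,3-dioxane
Conditions: CBr4, PPh3, CH2Cl2, 0 °C
Reagents that add atoms: carbon tetrabromide BrC(Br)(Br)Br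
Why: Ramirez (Corey–Fuchs type) dibromoolefination of this electrophilic ketone installs C7 as a 1,1-dianion equivalent, and the two identical CH2O arms on C11 remove any E/Z question for the later tetrasubstituted alkene.

Step 5
Reactants: 6 5-(dibromomethylene)-2,2-dimethyl-1,3-dioxane
Product: 8 2-bromo-2-(2,2-dimethyl-1,3-dioxan-5-ylidene)acetaldehyde, via lithium bromocarbenoid 7 (not isolated)
Conditions: n-BuLi, THF/Et2O, −105 °C; DMF; H2O
Reagents that add atoms: N,N-dimethylformamide CN(C)C=O
Why: Bromine–lithium exchange of a 1,1-dibromoalkene at very low temperature followed by formylation is a known route to α-bromo enals, and either bromine gives the same product because C11 is symmetric.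

Step 6
Reactants: 8 2-bromo-2-(2,2-dimethyl-1,3-dioxan-5-ylidene)acetaldehyde; 9 tert-butyldimethyl(prop-2-yn-1-yloxy)silane
Product: 10 (2R)-1-bromo-1-(2,2-dimethyl-1,3-dioxan-5-ylidene)-5-(tert-butyldimethylsilyloxy)pent-3-yn-2-ol
Conditions: Me2Zn, (R,R)-ProPhenol (20 mol %), Ph3PO (40 mol %), toluene, 4 °C
Reagents that add atoms: none
Why: Zinc–ProPhenol catalysed asymmetric alkynylation of an α-substituted enal forms C5–C6 and sets C6 (R at this stage) by catalyst-controlled attack on the Re face of the aldehyde.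

Step 7
Reactants: 10 (2R)-propargylic alcohol
Product: 12 (2R,3Z)-1-bromo-1-(2,2-dimethyl-1,3-dioxan-5-ylidene)-4-iodo-5-(tert-butyldimethylsilyloxy)pent-3-en-2-ol, via cyclic alkenylalanate 11 (not isolated)
Conditions: Red-Al, THF, 0 °C to rt; EtOAc; I2, −78 to 0 °C
Reagents that add atoms: iodine II
Why: Alkoxide-directed trans-hydroalumination of the propargylic alcohol puts H on C5 and Al on C4 in a five-membered alanate, and iodinolysis with retention gives the Z iodide with iodine cis to C6.

Step 8
Reactants: 12 (2R,3Z)-alkenyl iodide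
Product: 13 (2R,3E)-1-bromo-1-(2,2-dimethyl-1,3-dioxan-5-ylidene)-4-methyl-5-(tert-butyldimethylsilyloxy)pent-3-en-2-ol
Conditions: MeZnCl, Pd(PPh3)4 (5 mol %), THF, 0 °C to rt
Reagents that add atoms: methylzinc chloride C[Zn]Cl
Why: Negishi coupling proceeds with retention and much faster at the alkenyl iodide than at the hindered alkenyl bromide, which fixes the E-trisubstituted C4=C5 alkene (CH3 cis to C6).

Step 9
Reactants: 13 (2R,3E)-allylic alcohol
Product: 14 O6-TBS ether of 13 (West piece, C3–C7 and C11–C13; 6R)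
Conditions: TBSOTf, 2,6-lutidine, CH2Cl2, −78 to 0 °C
Reagents that add atoms: TBSOTf CC(C)(C)[Si](C)(C)OS(=O)(=O)C(F)(F)F
Why: Silyl triflate silylation covers the hindered bis-allylic carbinol as a poor leaving group that should tolerate t-BuLi and later Pd(0).

Step 10
Reactants: 14 West alkenyl bromide; 4 East Weinreb amide
Product: 16 (6R,10R)-C8 enone of the full C1–C13 chain (allyl ester at C1; TBS ethers on O3 O6 O10; acetonide on O12/O13), via alkenyllithium 15 (not isolated)
Conditions: t-BuLi (2 equiv), Et2O, −78 °C; then 4, −78 to −40 °C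
Reagents that add atoms: none
Why: Bromine–lithium exchange and acylation by a Weinreb amide join C7 to C8 and stop at the ketone through the chelated tetrahedral intermediate, while the hindered allyl ester next to C10 should be spared.

Step 11
Reactants: 16 C8 enone
Product: 17 (6R,8S,10R)-C8 allylic alcohol
Conditions: (R)-Me-CBS, catecholborane, toluene, −78 °C
Reagents that add atoms: none
Why: CBS reduction delivers hydride to the face fixed by the catalyst (large group the tetrasubstituted alkenyl C7, small group C9H2) to give the 8S carbinol, and catecholborane at low temperature leaves alkenes and esters alone.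

Step 12
Reactants: 17 C8 allylic alcohol
Product: 18 (6R,8S,10R)-C8 propionate
Conditions: (EtCO)2O, DMAP, Et3N, CH2Cl2, 0 °C
Reagents that add atoms: propionic anhydride CCC(=O)OC(=O)CC
Why: DMAP-catalysed acylation puts the final C8 ester on the only free hydroxyl with retention at C8.

Step 13
Reactants: 18 allyl ester
Product: 19 (6R,8S,10R)-C1 carboxylic acid
Conditions: Pd(PPh3)4 (5 mol %), morpholine, THF, rt
Reagents that add atoms: none
Why: Tsuji–Trost deallylation frees the acid under neutral conditions, and the C8 propionate should stay because its tetrasubstituted alkene does not bind Pd(0).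

Step 14
Reactants: 19 C1 carboxylic acid; 20 Meldrum's acid
Product: 21 5-acyl Meldrum's acid (enol form; 6R,8S,10R)
Conditions: EDCI·HCl, DMAP, CH2Cl2, 0 °C to rt
Reagents that add atoms: none
Why: Carbodiimide/DMAP C-acylation of Meldrum's acid, which also works with α,α-disubstituted acids, brings in C2 and the future CO2 tether as a latent acylketene.

Step 15
Reactants: 21 5-acyl Meldrum's acid
Product: 22 C3 primary allylic alcohol (6R,8S,10R)
Conditions: HF·pyridine, pyridine, THF, 0 °C
Reagents that add atoms: none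
Why: Buffered HF·pyridine cleaves a primary TBS ether much faster than the hindered secondary (O6) and tertiary (O10) ones and does not touch the acetonide.

Step 16
Reactants: 22 hydroxy acyl Meldrum's acid
Product: 24 twelve-membered allyl β-keto lactone (6R,8S,10R), via acylketene 23 (not isolated)
Conditions: slow addition to refluxing toluene (about 0.5 mM), 110 °C
Reagents that add atoms: none
Why: Thermolysis of an acyl Meldrum's acid releases an acylketene that is captured by the only hydroxyl (acylketene macrolactonisation), which closes an almost strain-free 12-membered ring under neutral conditions.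

Step 17
Reactants: 24 twelve-membered allyl β-keto lactone
Product: 26 ten-membered (4E)-cyclodec-4-enone (6R,8S,10R; O6 O10 TBS; C8 propionate; C7=C11 dioxanylidene), via allylpalladium enolate 25 (not isolated)
Conditions: Pd2(dba)3 (5 mol %), 2-[2-(diphenylphosphino)phenyl]-4,4-dimethyl-2-oxazoline (12 mol %), toluene (about 1 mM), 40 °C
Reagents that add atoms: none
Why: Proposed new method: Pd(0) ionises the primary C3–O bond of the lactone and opens the 12-membered ring to a syn-η3-allylpalladium β-keto carboxylate; loss of CO2 leaves the C1–C2 enolate on the same metal, and C2–C3 reductive elimination recloses the chain as the ten-membered carbocycle, smaller by the C and O of CO2. The closest known reaction type is the decarboxylative allylic alkylation of acyclic allyl β-keto esters (Tsuji–Trost/Carroll type), which has not been used to contract a macrocyclic lactone to a medium ring. The ring closes in the 10-endo mode at the unsubstituted terminus C3 and not 8-exo at C5, because C5 is secondary, is flanked by the silyloxy carbon C6, and attack there would give up the trisubstituted alkene. No stereocentre is formed: the E geometry of C4=C5 passes through the syn-allyl complex, and C6, C8 and C10 are not touched. Enolate regiochemistry is secured because C10 has no hydrogen; chemoselective ionisation is secured because the C8 propionate and the dioxane C–O bonds sit on a tetrasubstituted alkene that does not bind Pd(0) and O6 is a silyl ether; and the butenolide is kept masked so that C6–H is not acidic and is not lost from the allyl complex. High dilution, the metal holding both termini and the irreversible loss of CO2 should disfavour oligomers and pay for the added ring strain.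

Step 18
Reactants: 26 ten-membered cyclodecenone
Product: 27 tetraol (free O6 O10 O12 O13; 6R,8S,10R)
Conditions: 48 % aq HF, MeCN, 0 °C to rt
Reagents that add atoms: none
Why: Aqueous HF in acetonitrile removes both TBS ethers and hydrolyses the acetonide in one operation, while the propionate and the α-ketol should persist.

Step 19
Reactants: 27 tetraol
Product: 29 α-formyl butenolide (C12 lactone closed on O6; C13 aldehyde; 6R,8S,10R), via lactol 28 (not isolated)
Conditions: TEMPO (20 mol %), PhI(OAc)2 (3.3 equiv), CH2Cl2, rt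
Reagents that add atoms: none
Why: Oxoammonium oxidation prefers primary alcohols, so the aldehyde cis to O6 is trapped as the five-membered lactol and oxidised on to the butenolide (oxidative lactonisation of a Z-2-ene-1,4-diol), which differentiates the two CH2OH arms, and the other arm stops at the aldehyde.

Step 20
Reactants: 29 α-formyl butenolide
Product: 30 13-hydroxymethyl butenolide with free 10-OH (6R,8S,10R)
Conditions: NaBH4, CH2Cl2/MeOH, −78 °C
Reagents that add atoms: none
Why: At −78 °C borohydride reduces aldehydes far faster than ketones and C7 is fully substituted, so 1,2-reduction of the formyl group is expected with the hindered C1 ketone and the lactone left intact.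

Step 21
Reactants: 30 diol
Product: 31 10,13-diacetate (4E; 6R,8S,10R)
Conditions: Ac2O, Sc(OTf)3 (5 mol %), MeCN, −20 °C
Reagents that add atoms: acetic anhydride CC(=O)OC(C)=O
Why: Lewis acid catalysed acetylation acylates primary and tertiary alcohols without base, which avoids deprotonation of the now acidic C6–H and a base-induced α-ketol shift.

Step 22
Reactants: 31 10,13-diacetate
Product: 32 target CNP0285168.1 (4R,5R,6S,8S,10R)
Conditions: mCPBA, NaHCO3, CH2Cl2, 0 °C
Reagents that add atoms: mCPBA OOC(=O)c1cccc(Cl)c1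
Why: Prilezhaev epoxidation should touch only the electron-rich C4=C5 alkene and only its outer face, and in the conformer with C6–H eclipsing C4–CH3 (minimal A1,3 strain) that face lies on the side of the C6–O bond, which with syn addition to the E-alkene gives 4R,5R.

Compound list
1 | (R)-citramalic acid | C[C@@](O)(CC(=O)O)C(=O)O | starting material
2 | diallyl (R)-citramalate | C[C@@](O)(CC(=O)OCC=C)C(=O)OCC=C | intermediate
3 | diallyl (R)-2-(tert-butyldimethylsilyloxy)-2-methylbutanedioate | C[C@@](O[Si](C)(C)C(C)(C)C)(CC(=O)OCC=C)C(=O)OCC=C | intermediate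
4 | allyl (R)-2-(tert-butyldimethylsilyloxy)-4-[methoxy(methyl)amino]-2-methyl-4-oxobutanoate | C[C@@](O[Si](C)(C)C(C)(C)C)(CC(=O)N(C)OC)C(=O)OCC=C | intermediate
5 | 2,2-dimethyl-1,3-dioxan-5-one | CC1(C)OCC(=O)CO1 | starting material
6 | 5-(dibromomethylene)-2,2-dimethyl-1,3-dioxane | CC1(C)OCC(=C(Br)Br)CO1 | intermediate
7 | lithium bromocarbenoid (not isolated) | CC1(C)OCC(=C(Br)[Li])CO1 | intermediate
8 | 2-bromo-2-(2,2-dimethyl-1,3-dioxan-5-ylidene)acetaldehyde | CC1(C)OCC(=C(Br)C=O)CO1 | intermediate
9 | tert-butyldimethyl(prop-2-yn-1-yloxy)silane | C#CCO[Si](C)(C)C(C)(C)C | starting material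
10 | (2R)-1-bromo-1-(2,2-dimethyl-1,3-dioxan-5-ylidene)-5-(tert-butyldimethylsilyloxy)pent-3-yn-2-ol | CC1(C)OCC(=C(Br)[C@H](O)C#CCO[Si](C)(C)C(C)(C)C)CO1 | intermediate
11 | cyclic sodium alkenylalanate (not isolated) | [Na+].COCCO[Al-]1(OCCOC)O[C@@H](C(Br)=C2COC(C)(C)OC2)C=C1CO[Si](C)(C)C(C)(C)C | intermediate
12 | (2R,3Z)-4-iodo allylic alcohol | CC1(C)OCC(=C(Br)[C@H](O)/C=C(I)/CO[Si](C)(C)C(C)(C)C)CO1 | intermediate
13 | (2R,3E)-4-methyl allylic alcohol | CC1(C)OCC(=C(Br)[C@H](O)/C=C(C)/CO[Si](C)(C)C(C)(C)C)CO1 | intermediate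
14 | West alkenyl bromide, O6-TBS ether (6R) | CC1(C)OCC(=C(Br)[C@H](O[Si](C)(C)C(C)(C)C)/C=C(C)/CO[Si](C)(C)C(C)(C)C)CO1 | intermediate
15 | alkenyllithium (not isolated) | CC1(C)OCC(=C([Li])[C@H](O[Si](C)(C)C(C)(C)C)/C=C(C)/CO[Si](C)(C)C(C)(C)C)CO1 | intermediate
16 | (6R,10R)-C8 enone | C=CCOC(=O)[C@](C)(O[Si](C)(C)C(C)(C)C)CC(=O)C(=C1COC(C)(C)OC1)[C@H](O[Si](C)(C)C(C)(C)C)/C=C(C)/CO[Si](C)(C)C(C)(C)C | intermediate
17 | (6R,8S,10R)-C8 allylic alcohol | C=CCOC(=O)[C@](C)(O[Si](C)(C)C(C)(C)C)C[C@H](O)C(=C1COC(C)(C)OC1)[C@H](O[Si](C)(C)C(C)(C)C)/C=C(C)/CO[Si](C)(C)C(C)(C)C | intermediate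
18 | (6R,8S,10R)-C8 propionate, allyl ester | C=CCOC(=O)[C@](C)(O[Si](C)(C)C(C)(C)C)C[C@H](OC(=O)CC)C(=C1COC(C)(C)OC1)[C@H](O[Si](C)(C)C(C)(C)C)/C=C(C)/CO[Si](C)(C)C(C)(C)C | intermediate
19 | (6R,8S,10R)-C1 carboxylic acid | OC(=O)[C@](C)(O[Si](C)(C)C(C)(C)C)C[C@H](OC(=O)CC)C(=C1COC(C)(C)OC1)[C@H](O[Si](C)(C)C(C)(C)C)/C=C(C)/CO[Si](C)(C)C(C)(C)C | intermediate
20 | Meldrum's acid | CC1(C)OC(=O)CC(=O)O1 | starting material
21 | 5-acyl Meldrum's acid, enol form | CC1(C)OC(=O)C(=C(O)[C@](C)(O[Si](C)(C)C(C)(C)C)C[C@H](OC(=O)CC)C(=C2COC(C)(C)OC2)[C@H](O[Si](C)(C)C(C)(C)C)/C=C(C)/CO[Si](C)(C)C(C)(C)C)C(=O)O1 | intermediate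
22 | 5-acyl Meldrum's acid with free C3–OH | CC1(C)OC(=O)C(=C(O)[C@](C)(O[Si](C)(C)C(C)(C)C)C[C@H](OC(=O)CC)C(=C2COC(C)(C)OC2)[C@H](O[Si](C)(C)C(C)(C)C)/C=C(C)/CO)C(=O)O1 | intermediate
23 | acylketene (not isolated) | O=C=CC(=O)[C@](C)(O[Si](C)(C)C(C)(C)C)C[C@H](OC(=O)CC)C(=C1COC(C)(C)OC1)[C@H](O[Si](C)(C)C(C)(C)C)/C=C(C)/CO | intermediate
24 | twelve-membered allyl β-keto lactone | O=C1CC(=O)[C@](C)(O[Si](C)(C)C(C)(C)C)C[C@H](OC(=O)CC)C(=C2COC(C)(C)OC2)[C@H](O[Si](C)(C)C(C)(C)C)/C=C(C)/CO1 | intermediate
25 | allylpalladium enolate, drawn as σ-allyl form without ligands (not isolated) | C=C([O-])[C@](C)(O[Si](C)(C)C(C)(C)C)C[C@H](OC(=O)CC)C(=C1COC(C)(C)OC1)[C@H](O[Si](C)(C)C(C)(C)C)/C=C(C)/C[Pd+] | intermediate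
26 | ten-membered (4E)-cyclodecenone | O=C1[C@](C)(O[Si](C)(C)C(C)(C)C)C[C@H](OC(=O)CC)C(=C2COC(C)(C)OC2)[C@H](O[Si](C)(C)C(C)(C)C)/C=C(C)/CC1 | intermediate
27 | tetraol | O=C1[C@](C)(O)C[C@H](OC(=O)CC)C(=C(CO)CO)[C@H](O)/C=C(C)/CC1 | intermediate
28 | C12 lactol (not isolated) | O=C1[C@](C)(O)C[C@H](OC(=O)CC)C2=C(CO)C(O)O[C@@H]2/C=C(C)/CC1 | intermediate
29 | α-formyl butenolide | O=C1[C@](C)(O)C[C@H](OC(=O)CC)C2=C(C=O)C(=O)O[C@@H]2/C=C(C)/CC1 | intermediate
30 | 10,13-diol butenolide | O=C1[C@](C)(O)C[C@H](OC(=O)CC)C2=C(CO)C(=O)O[C@@H]2/C=C(C)/CC1 | intermediate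
31 | 10,13-diacetate, 4E-alkene | O=C1[C@](C)(OC(C)=O)C[C@H](OC(=O)CC)C2=C(COC(C)=O)C(=O)O[C@@H]2/C=C(C)/CC1 | intermediate
32 | CNP0285168.1 | CCC(=O)O[C@H]1C[C@@](C)(OC(C)=O)C(=O)CC[C@@]2(C)O[C@@H]2[C@H]2OC(=O)C(COC(C)=O)=C12 | target

Total steps: 22. Longest linear sequence: 19 (steps 4–22, from 5).

Steps most likely to fail

Step 17. The ten-membered closure is slow, so proton transfer to the enolate, loss of a proton from the allyl complex or intermolecular allylation may win. The fallback sets out from 21 and comes back at 26, and it makes the same C2–C3 bond by a known Tsuji–Trost macrocyclisation with a stabilised nucleophile. Compound 21 is heated with methanol in toluene to the methyl β-keto ester F1. HF·pyridine cleaves the primary silyl ether to the allylic alcohol F2. Methyl chloroformate/pyridine gives the allylic carbonate F3. Pd(PPh3)4/dppe in THF at high dilution closes the ten-membered β-keto ester F4. Krapcho demethoxycarbonylation (LiCl, wet DMSO, heat) then gives 26.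

Step 10. The hindered, basic alkenyllithium may enolise the Weinreb amide, with β-elimination of the silyloxide, or may acylate too slowly. The fallback sets out from 4 and 14 and comes back at 16, and it replaces acylation by carbonyl addition and oxidation. Compound 4 is reduced with DIBAL-H at −78 °C to the aldehyde F5. Alkenyllithium 15 from 14 is transmetallated with CeCl3 and added to F5 to give the C8-epimeric allylic alcohols F6. Dess–Martin oxidation gives 16.

Step 18. Once O6 is free next to the electron-rich tetrasubstituted alkene, acid may ionise the bis-allylic C6–O bond, which would lead to cyclodehydration or loss of configuration. The fallback sets out from 26 and comes back at 29, and it frees O6 only after the alkene has been made electron-poor. Aqueous acetic acid removes the acetonide alone to give the diol F7. MnO2 gives the dialdehyde F8. HF·pyridine then removes both silyl groups, and O6 closes on the cis formyl group to give the lactol aldehyde F9. TEMPO/PhI(OAc)2 gives 29.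

Further compounds
F1 | step 17 | methyl β-keto ester | COC(=O)CC(=O)[C@](C)(O[Si](C)(C)C(C)(C)C)C[C@H](OC(=O)CC)C(=C1COC(C)(C)OC1)[C@H](O[Si](C)(C)C(C)(C)C)/C=C(C)/CO[Si](C)(C)C(C)(C)C
F2 | step 17 | allylic alcohol | COC(=O)CC(=O)[C@](C)(O[Si](C)(C)C(C)(C)C)C[C@H](OC(=O)CC)C(=C1COC(C)(C)OC1)[C@H](O[Si](C)(C)C(C)(C)C)/C=C(C)/CO
F3 | step 17 | allylic carbonate | COC(=O)CC(=O)[C@](C)(O[Si](C)(C)C(C)(C)C)C[C@H](OC(=O)CC)C(=C1COC(C)(C)OC1)[C@H](O[Si](C)(C)C(C)(C)C)/C=C(C)/COC(=O)OC
F4 | step 17 | ten-membered β-keto ester | O=C1[C@](C)(O[Si](C)(C)C(C)(C)C)C[C@H](OC(=O)CC)C(=C2COC(C)(C)OC2)[C@H](O[Si](C)(C)C(C)(C)C)/C=C(C)/CC1C(=O)OC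
F5 | step 10 | aldehyde | C[C@@](O[Si](C)(C)C(C)(C)C)(CC=O)C(=O)OCC=C
F6 | step 10 | C8-epimeric allylic alcohols | C=CCOC(=O)[C@](C)(O[Si](C)(C)C(C)(C)C)CC(O)C(=C1COC(C)(C)OC1)[C@H](O[Si](C)(C)C(C)(C)C)/C=C(C)/CO[Si](C)(C)C(C)(C)C
F7 | step 18 | diol | O=C1[C@](C)(O[Si](C)(C)C(C)(C)C)C[C@H](OC(=O)CC)C(=C(CO)CO)[C@H](O[Si](C)(C)C(C)(C)C)/C=C(C)/CC1
F8 | step 18 | dialdehyde | O=C1[C@](C)(O[Si](C)(C)C(C)(C)C)C[C@H](OC(=O)CC)C(=C(C=O)C=O)[C@H](O[Si](C)(C)C(C)(C)C)/C=C(C)/CC1
F9 | step 18 | lactol aldehyde | O=C1[C@](C)(O)C[C@H](OC(=O)CC)C2=C(C=O)C(O)O[C@@H]2/C=C(C)/CC1
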